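**Assumption:** Piv = pivaloyl (2,2-dimethylpropanoyl); the ylide-face selectivity of 2,5-dimethylthiolane known from benzylide epoxidations ((2S,5S)-sulfide gives (R,R)-epoxides) is taken to carry over to o-quinone methide acceptors, where the same attack makes the ring C2 centre S. The two annulations are designed by analogy and have not been demonstrated on these substrates.

## Retrosynthetic overview

1. Target ⇐ reductive removal of nine acyl groups ⇐ Heck attachment of the 4-acetoxystyryl arm to a C4-bromo bis(dihydrobenzofuran) octapivalate.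
2. Lower dihydrobenzofuran (formed second) ⇐ intermolecular Michael addition of a chiral sulfonium benzylide (ylide carbon = C2, carried on C7 of the upper ring system) to an o-quinone methide (methide carbon = C3), then 5-exo SN2 closure.
3. Upper dihydrobenzofuran (formed first) ⇐ the same Michael/ring closure between the 2,4-bis(pivaloyloxy)benzyl sulfonium ylide and the o-quinone methide of the central resorcinol ring.
4. o-Quinone methide precursors (o-hydroxybenzhydryl sulfones) ⇐ o-hydroxybenzophenones (ortho-lithiation/nitrile addition for the central ring; Vilsmeier/Grignard/oxidation for the bromo ring); chelation-controlled pivaloylation leaves only the ring-forming OH free.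
5. Stereocontrol: C2-symmetric (2S,5S)-2,5-dimethylthiolane (from (2R,5R)-hexane-2,5-diol) on both ylides fixes C2; trans ring closure fixes C3.

## Route

**Chiral sulfide**

Step 1
Reactants: 1 (2R,5R)-hexane-2,5-diol
Product: 2 (2R,5R)-hexane-2,5-diyl dimethanesulfonate
Conditions: MsCl (2.5 equiv), Et3N, CH2Cl2, −20 → 0 °C
Reagents that add atoms: methanesulfonyl chloride CS(=O)(=O)Cl
Why: O-sulfonylation (mesylation) activates both secondary alcohols without touching the C–O stereocentres, so the (R,R) configuration is kept.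

Step 2
Reactants: 2 (2R,5R)-hexane-2,5-diyl dimethanesulfonate
Product: 3 (2S,5S)-2,5-dimethylthiolane
Conditions: Na2S·9H2O, DMSO, 25 °C; distillation
Reagents that add atoms: sodium sulfide [Na+].[Na+].[S-2]
Why: Double SN2 thioetherification inverts both carbinol carbons, turning the (R,R)-bis-mesylate into the C2-symmetric (2S,5S)-thiolane.

**First ylide precursor**

Step 3
Reactants: 4 4-methylbenzene-1,3-diol (4-methylresorcinol)
Product: 5 4-methyl-1,3-phenylene bis(2,2-dimethylpropanoate)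
Conditions: PivCl (2.3 equiv), Et3N, DMAP (cat.), CH2Cl2, 0 °C → rt
Reagents that add atoms: pivaloyl chloride CC(C)(C)C(=O)Cl
Why: Base-mediated esterification of both phenols; the acyloxy groups make the arene electron-poor, so the later benzylic bromide and sulfonium salt are stable.

Step 4
Reactants: 5 4-methyl-1,3-phenylene bis(2,2-dimethylpropanoate)
Product: 6 4-(bromomethyl)-1,3-phenylene bis(2,2-dimethylpropanoate)
Conditions: NBS (1.05 equiv), AIBN (cat.), PhCF3, 85 °C
Reagents that add atoms: N-bromosuccinimide O=C1CCC(=O)N1Br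
Why: Wohl–Ziegler radical bromination is selective for the benzylic methyl because the ring is deactivated and pivalates carry no abstractable α-hydrogens.

Step 5
Reactants: 6 4-(bromomethyl)-1,3-phenylene bis(2,2-dimethylpropanoate); 3 (2S,5S)-2,5-dimethylthiolane
Product: 7 (2S,5S)-1-[2,4-bis(pivaloyloxy)benzyl]-2,5-dimethylthiolan-1-ium tetrafluoroborate
Conditions: AgBF4 (1.05 equiv), CH2Cl2, −20 °C → rt, dark
Reagents that add atoms: silver tetrafluoroborate [Ag+].F[B-](F)(F)F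
Why: Silver-assisted SN2 S-alkylation; because the thiolane is C2-symmetric the sulfonium sulfur is not a stereocentre and a single salt forms.

**Central-ring o-quinone methide precursor**

Step 6
Reactants: 8 2,4-dimethoxybenzaldehyde
Product: 9 2-(2,4-dimethoxyphenyl)-1,3-dioxolane
Conditions: ethylene glycol, p-TsOH (cat.), toluene, reflux (Dean–Stark)
Reagents that add atoms: ethane-1,2-diol OCCO
Why: Acid-catalysed acetalisation with azeotropic water removal masks the aldehyde against the organolithium chemistry of the next step.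

Step 7
Reactants: 9 2-(2,4-dimethoxyphenyl)-1,3-dioxolane; 10 3,5-dimethoxybenzonitrile
Product: 13 3-(3,5-dimethoxybenzoyl)-2,4-dimethoxybenzaldehyde, via aryllithium 11 (not isolated), via N-lithio ketimine 12 (not isolated)
Conditions: n-BuLi (1.1 equiv), THF, 0 °C; then 10, 0 °C → rt; then 3 M HCl, THF, 50 °C
Reagents that add atoms: water O
Why: Directed ortho-metalation occurs at the position flanked by both methoxy groups, the aryllithium adds once to the nitrile (the N-lithio ketimine resists over-addition), and aqueous acid hydrolyses ketimine and acetal together.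

Step 8
Reactants: 13 3-(3,5-dimethoxybenzoyl)-2,4-dimethoxybenzaldehyde
Product: 14 3-(3,5-dihydroxybenzoyl)-2,4-dihydroxybenzaldehyde
Conditions: BBr3 (8 equiv), CH2Cl2, −78 °C → rt; ice-water
Reagents that add atoms: none
Why: Lewis-acid aryl methyl ether cleavage is safe at this stage because the substrate holds only aryl ketone and aldehyde functions and no ionisable benzylic C–O bond.

Step 9
Reactants: 14 3-(3,5-dihydroxybenzoyl)-2,4-dihydroxybenzaldehyde
Product: 15 5-[3-formyl-2-hydroxy-6-(pivaloyloxy)benzoyl]-1,3-phenylene dipivalate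
Conditions: PivCl (3.1 equiv), Et3N, CH2Cl2, −20 → 0 °C
Reagents that add atoms: pivaloyl chloride CC(C)(C)C(=O)Cl
Why: Chemoselective esterification: the hydroxyl lying between the two carbonyl groups is hydrogen-bonded and hindered and stays free while the three other phenols are acylated.

Step 10
Reactants: 15 5-[3-formyl-2-hydroxy-6-(pivaloyloxy)benzoyl]-1,3-phenylene dipivalate
Product: 16 rac-5-{hydroxy[2-hydroxy-3-(hydroxymethyl)-6-(pivaloyloxy)phenyl]methyl}-1,3-phenylene dipivalate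
Conditions: NaBH4, CeCl3·7H2O, THF/MeOH, −20 → 0 °C; AcOH quench
Reagents that add atoms: none
Why: Luche-type borohydride reduction converts aldehyde and diaryl ketone into alcohols under buffered low-temperature conditions chosen so the hindered pivalates neither cleave nor migrate; the new carbinol centre is racemic and is erased in step 12.

Step 11
Reactants: 16 rac-5-{hydroxy[2-hydroxy-3-(hydroxymethyl)-6-(pivaloyloxy)phenyl]methyl}-1,3-phenylene dipivalate
Product: 17 rac-5-{[2-hydroxy-3-(hydroxymethyl)-6-(pivaloyloxy)phenyl](tosyl)methyl}-1,3-phenylene dipivalate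
Conditions: p-TolSO2H (1.3 equiv), CH2Cl2, rt
Reagents that add atoms: 4-methylbenzenesulfinic acid Cc1ccc(cc1)S(=O)O
Why: SN1 substitution: the doubly benzylic ortho-hydroxy carbinol ionises under mild acid and is captured at sulfur by the sulfinate, while the primary benzylic alcohol does not ionise.

**First key step and elaboration**

Step 12
Reactants: 17 rac-5-{[2-hydroxy-3-(hydroxymethyl)-6-(pivaloyloxy)phenyl](tosyl)methyl}-1,3-phenylene dipivalate; 7 (2S,5S)-1-[2,4-bis(pivaloyloxy)benzyl]-2,5-dimethylthiolan-1-ium tetrafluoroborate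
Product: 21 (2S,3S)-2-[2,4-bis(pivaloyloxy)phenyl]-3-[3,5-bis(pivaloyloxy)phenyl]-7-(hydroxymethyl)-2,3-dihydro-1-benzofuran-4-yl pivalate, via o-quinone methide 18 (not isolated), via sulfonium ylide 19 (not isolated), via betaine 20 (not isolated)
Conditions: 7 (1.3 equiv), Cs2CO3 (3 equiv), CH2Cl2/MeCN 4:1, −20 → 0 °C, 17 added slowly
Reagents that add atoms: none
Why: Carbonate unmasks o-quinone methide 18 and ylide 19, the ylide carbon adds in an intermolecular Michael (1,4-) addition to the methide carbon (C2–C3 bond) and betaine 20 closes by 5-exo-tet SN2 at the sulfonium carbon (Michael-initiated ring closure); the (2S,5S)-thiolane shields one ylide face so C2 becomes S, and the anti betaine closes to the favoured 2,3-trans ring, making C3 S.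

Step 13
Reactants: 21 (2S,3S)-2-[2,4-bis(pivaloyloxy)phenyl]-3-[3,5-bis(pivaloyloxy)phenyl]-7-(hydroxymethyl)-2,3-dihydro-1-benzofuran-4-yl pivalate
Product: 22 (2S,3S)-2-[2,4-bis(pivaloyloxy)phenyl]-3-[3,5-bis(pivaloyloxy)phenyl]-7-(bromomethyl)-2,3-dihydro-1-benzofuran-4-yl pivalate
Conditions: CBr4, PPh3, CH2Cl2, 0 °C
Reagents that add atoms: carbon tetrabromide BrC(Br)(Br)Br
Why: The Appel reaction converts the primary benzylic alcohol into the bromide under neutral conditions that preserve the esters and both ring stereocentres.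

Step 14
Reactants: 22 (2S,3S)-2-[2,4-bis(pivaloyloxy)phenyl]-3-[3,5-bis(pivaloyloxy)phenyl]-7-(bromomethyl)-2,3-dihydro-1-benzofuran-4-yl pivalate; 3 (2S,5S)-2,5-dimethylthiolane
Product: 23 (2S,5S)-1-{[(2S,3S)-2-[2,4-bis(pivaloyloxy)phenyl]-3-[3,5-bis(pivaloyloxy)phenyl]-4-(pivaloyloxy)-2,3-dihydro-1-benzofuran-7-yl]methyl}-2,5-dimethylthiolan-1-ium tetrafluoroborate
Conditions: AgBF4 (1.05 equiv), CH2Cl2, −20 °C → rt, dark
Reagents that add atoms: silver tetrafluoroborate [Ag+].F[B-](F)(F)F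
Why: Silver-assisted SN2 S-alkylation as in step 5; the para-acyloxy group keeps the benzylic position from ionising and the two ring stereocentres are not involved.

**Bromo-ring o-quinone methide precursor**

Step 15
Reactants: 24 1-bromo-3,5-dimethoxybenzene
Product: 26 2-bromo-4,6-dimethoxybenzaldehyde, via iminium salt 25 (not isolated)
Conditions: POCl3 (1.5 equiv), DMF, 0 → 90 °C; then H2O
Reagents that add atoms: N,N-dimethylformamide CN(C)C=O; water O
Why: Vilsmeier–Haack formylation takes place para to one methoxy group and ortho to the other (next to bromine), and the iminium salt is hydrolysed on work-up.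

Step 16
Reactants: 26 2-bromo-4,6-dimethoxybenzaldehyde; 27 3,5-dimethoxyphenylmagnesium chloride (1.0 M in THF)
Product: 28 rac-(2-bromo-4,6-dimethoxyphenyl)(3,5-dimethoxyphenyl)methanol
Conditions: THF, −10 → 0 °C; aq. NH4Cl
Reagents that add atoms: none
Why: Grignard 1,2-addition to the aldehyde proceeds at low temperature without halogen–magnesium exchange at the aryl bromide; the racemic carbinol centre is planarised later.

Step 17
Reactants: 28 rac-(2-bromo-4,6-dimethoxyphenyl)(3,5-dimethoxyphenyl)methanol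
Product: 29 (2-bromo-4,6-dimethoxyphenyl)(3,5-dimethoxyphenyl)methanone
Conditions: activated MnO2 (15 equiv), CH2Cl2, reflux
Reagents that add atoms: none
Why: Benzylic alcohol oxidation gives the benzophenone so that demethylation can be run without an ionisable diaryl carbinol.

Step 18
Reactants: 29 (2-bromo-4,6-dimethoxyphenyl)(3,5-dimethoxyphenyl)methanone
Product: 30 (2-bromo-4,6-dihydroxyphenyl)(3,5-dihydroxyphenyl)methanone
Conditions: BBr3 (8 equiv), CH2Cl2, −78 °C → rt; ice-water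
Reagents that add atoms: none
Why: Lewis-acid aryl methyl ether cleavage; ketone and aryl bromide are inert to BBr3.

Step 19
Reactants: 30 (2-bromo-4,6-dihydroxyphenyl)(3,5-dihydroxyphenyl)methanone
Product: 31 5-[2-bromo-6-hydroxy-4-(pivaloyloxy)benzoyl]-1,3-phenylene dipivalate
Conditions: PivCl (3.1 equiv), Et3N, CH2Cl2, −20 → 0 °C
Reagents that add atoms: pivaloyl chloride CC(C)(C)C(=O)Cl
Why: Chemoselective esterification: the hydroxyl ortho to the ketone is chelated and stays free while the para-hydroxyl and the two resorcinol hydroxyls are acylated.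

Step 20
Reactants: 31 5-[2-bromo-6-hydroxy-4-(pivaloyloxy)benzoyl]-1,3-phenylene dipivalate
Product: 32 rac-5-{[2-bromo-6-hydroxy-4-(pivaloyloxy)phenyl](hydroxy)methyl}-1,3-phenylene dipivalate
Conditions: NaBH4, CeCl3·7H2O, THF/MeOH, −20 → 0 °C; AcOH quench
Reagents that add atoms: none
Why: Borohydride (Luche) reduction of the o-hydroxybenzophenone gives the o-hydroxybenzhydrol; its racemic centre is removed in step 22.

Step 21
Reactants: 32 rac-5-{[2-bromo-6-hydroxy-4-(pivaloyloxy)phenyl](hydroxy)methyl}-1,3-phenylene dipivalate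
Product: 33 rac-5-{[2-bromo-6-hydroxy-4-(pivaloyloxy)phenyl](tosyl)methyl}-1,3-phenylene dipivalate
Conditions: p-TolSO2H (1.3 equiv), CH2Cl2, rt
Reagents that add atoms: 4-methylbenzenesulfinic acid Cc1ccc(cc1)S(=O)O
Why: SN1 sulfonylation as in step 11 gives the base-triggered o-quinone methide precursor; the styryl arm is deliberately absent here so no cation–olefin cyclisation can compete.

**Second key step and endgame**

Step 22
Reactants: 33 rac-5-{[2-bromo-6-hydroxy-4-(pivaloyloxy)phenyl](tosyl)methyl}-1,3-phenylene dipivalate; 23 (2S,5S)-1-{[(2S,3S)-2-[2,4-bis(pivaloyloxy)phenyl]-3-[3,5-bis(pivaloyloxy)phenyl]-4-(pivaloyloxy)-2,3-dihydro-1-benzofuran-7-yl]methyl}-2,5-dimethylthiolan-1-ium tetrafluoroborate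
Product: 37 (2S,3S)-4-bromo-3-[3,5-bis(pivaloyloxy)phenyl]-2-{(2S,3S)-2-[2,4-bis(pivaloyloxy)phenyl]-3-[3,5-bis(pivaloyloxy)phenyl]-4-(pivaloyloxy)-2,3-dihydro-1-benzofuran-7-yl}-2,3-dihydro-1-benzofuran-6-yl pivalate, via o-quinone methide 34 (not isolated), via sulfonium ylide 35 (not isolated), via betaine 36 (not isolated)
Conditions: 23 (1.2 equiv), Cs2CO3 (3 equiv), CH2Cl2/MeCN 4:1, −20 → 0 °C, 33 added slowly
Reagents that add atoms: none
Why: As in step 12, ylide 35 undergoes intermolecular Michael addition to o-quinone methide 34 (the C2–C3 bond joining the two halves) and betaine 36 ring-closes by SN2 at the sulfonium carbon; the (2S,5S)-thiolane again dictates the ylide face so C2 is S irrespective of the remote upper-ring stereocentres, and trans closure makes C3 S.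

Step 23
Reactants: 37 octapivalate bromide (as named in step 22); 38 4-ethenylphenyl acetate (4-acetoxystyrene)
Product: 39 (2S,3S)-4-[(E)-2-(4-acetoxyphenyl)ethenyl]-3-[3,5-bis(pivaloyloxy)phenyl]-2-{(2S,3S)-2-[2,4-bis(pivaloyloxy)phenyl]-3-[3,5-bis(pivaloyloxy)phenyl]-4-(pivaloyloxy)-2,3-dihydro-1-benzofuran-7-yl}-2,3-dihydro-1-benzofuran-6-yl pivalate
Conditions: 38 (2 equiv), Pd(OAc)2 (5 mol%), P(o-tol)3 (12 mol%), Et3N, DMF, 95 °C
Reagents that add atoms: none
Why: Mizoroki–Heck reaction: oxidative addition at the aryl bromide, syn insertion of the styrene and syn β-hydride elimination give the (E)-stilbene, leaving esters and sp3 stereocentres untouched.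

Step 24
Reactants: 39 nona-ester (as named in step 23)
Product: 40 4-[(2S,3S)-7-[(2S,3S)-3-(3,5-dihydroxyphenyl)-6-hydroxy-4-[(E)-2-(4-hydroxyphenyl)ethenyl]-2,3-dihydro-1-benzofuran-2-yl]-3-(3,5-dihydroxyphenyl)-4-hydroxy-2,3-dihydro-1-benzofuran-2-yl]benzene-1,3-diol (CNP0397447.1)
Conditions: DIBAL-H (30 equiv), CH2Cl2, −78 °C; MeOH, then aq. citric acid/Rochelle salt (pH 4–5), 0 °C, argon
Reagents that add atoms: none
Why: Hydride reduction of the nine aryl esters at low temperature liberates the phenols without free phenoxide or strong acid, which avoids quinone-methide opening of the dihydrobenzofurans (and re-closure on the wrong resorcinol oxygen) and leaves the (E)-alkene and all four stereocentres unchanged.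

## Compound list

1 | (2R,5R)-hexane-2,5-diol | C[C@@H](O)CC[C@@H](C)O | starting material
2 | (2R,5R)-hexane-2,5-diyl dimethanesulfonate | C[C@@H](OS(C)(=O)=O)CC[C@@H](C)OS(C)(=O)=O | intermediate
3 | (2S,5S)-2,5-dimethylthiolane | C[C@H]1CC[C@H](C)S1 | intermediate
4 | 4-methylbenzene-1,3-diol | Cc1ccc(O)cc1O | starting material
5 | 4-methyl-1,3-phenylene bis(2,2-dimethylpropanoate) | Cc1ccc(OC(=O)C(C)(C)C)cc1OC(=O)C(C)(C)C | intermediate
6 | 4-(bromomethyl)-1,3-phenylene bis(2,2-dimethylpropanoate) | BrCc1ccc(OC(=O)C(C)(C)C)cc1OC(=O)C(C)(C)C | intermediate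
7 | (2S,5S)-1-[2,4-bis(pivaloyloxy)benzyl]-2,5-dimethylthiolan-1-ium tetrafluoroborate | C[C@H]1CC[C@H](C)[S+]1Cc1ccc(OC(=O)C(C)(C)C)cc1OC(=O)C(C)(C)C.F[B-](F)(F)F | intermediate
8 | 2,4-dimethoxybenzaldehyde | COc1ccc(C=O)c(OC)c1 | starting material
9 | 2-(2,4-dimethoxyphenyl)-1,3-dioxolane | COc1ccc(C2OCCO2)c(OC)c1 | intermediate
10 | 3,5-dimethoxybenzonitrile | COc1cc(OC)cc(C#N)c1 | starting material
11 | [3-(1,3-dioxolan-2-yl)-2,6-dimethoxyphenyl]lithium | [Li]c1c(OC)ccc(C2OCCO2)c1OC | intermediate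
12 | N-lithio ketimine of [3-(1,3-dioxolan-2-yl)-2,6-dimethoxyphenyl](3,5-dimethoxyphenyl)methanone | [Li]N=C(c1cc(OC)cc(OC)c1)c1c(OC)ccc(C2OCCO2)c1OC | intermediate
13 | 3-(3,5-dimethoxybenzoyl)-2,4-dimethoxybenzaldehyde | COc1cc(OC)cc(c1)C(=O)c1c(OC)ccc(C=O)c1OC | intermediate
14 | 3-(3,5-dihydroxybenzoyl)-2,4-dihydroxybenzaldehyde | Oc1cc(O)cc(c1)C(=O)c1c(O)ccc(C=O)c1O | intermediate
15 | 5-[3-formyl-2-hydroxy-6-(pivaloyloxy)benzoyl]-1,3-phenylene dipivalate | CC(C)(C)C(=O)Oc1cc(OC(=O)C(C)(C)C)cc(c1)C(=O)c1c(OC(=O)C(C)(C)C)ccc(C=O)c1O | intermediate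
16 | rac-5-{hydroxy[2-hydroxy-3-(hydroxymethyl)-6-(pivaloyloxy)phenyl]methyl}-1,3-phenylene dipivalate (racemic carbinol) | CC(C)(C)C(=O)Oc1cc(OC(=O)C(C)(C)C)cc(c1)C(O)c1c(OC(=O)C(C)(C)C)ccc(CO)c1O | intermediate
17 | rac-5-{[2-hydroxy-3-(hydroxymethyl)-6-(pivaloyloxy)phenyl](tosyl)methyl}-1,3-phenylene dipivalate (racemic) | CC(C)(C)C(=O)Oc1cc(OC(=O)C(C)(C)C)cc(c1)C(c1c(OC(=O)C(C)(C)C)ccc(CO)c1O)S(=O)(=O)c1ccc(C)cc1 | intermediate
18 | 5-{[3-(hydroxymethyl)-2-oxo-6-(pivaloyloxy)cyclohexa-3,5-dien-1-ylidene]methyl}-1,3-phenylene dipivalate (o-quinone methide, alkene geometry not fixed) | O=C1C(CO)=CC=C(OC(=O)C(C)(C)C)C1=Cc1cc(OC(=O)C(C)(C)C)cc(OC(=O)C(C)(C)C)c1 | intermediate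
19 | ylide of 7: (2S,5S)-2,5-dimethylthiolan-1-ium-1-yl [2,4-bis(pivaloyloxy)phenyl]methanide | C[C@H]1CC[C@H](C)[S+]1[CH-]c1ccc(OC(=O)C(C)(C)C)cc1OC(=O)C(C)(C)C | intermediate
20 | betaine from 18 and 19 (phenoxide / sulfonium; C–S carbon has the configuration that inverts to 2S, diaryl methine as in 21) | [O-]c1c(CO)ccc(OC(=O)C(C)(C)C)c1[C@H](c1cc(OC(=O)C(C)(C)C)cc(OC(=O)C(C)(C)C)c1)[C@H](c1ccc(OC(=O)C(C)(C)C)cc1OC(=O)C(C)(C)C)[S+]1[C@@H](C)CC[C@@H]1C | intermediate
21 | (2S,3S)-2-[2,4-bis(pivaloyloxy)phenyl]-3-[3,5-bis(pivaloyloxy)phenyl]-7-(hydroxymethyl)-2,3-dihydro-1-benzofuran-4-yl pivalate (trans) | OCc1ccc(OC(=O)C(C)(C)C)c2c1O[C@H](c1ccc(OC(=O)C(C)(C)C)cc1OC(=O)C(C)(C)C)[C@H]2c1cc(OC(=O)C(C)(C)C)cc(OC(=O)C(C)(C)C)c1 | intermediate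
22 | (2S,3S)-2-[2,4-bis(pivaloyloxy)phenyl]-3-[3,5-bis(pivaloyloxy)phenyl]-7-(bromomethyl)-2,3-dihydro-1-benzofuran-4-yl pivalate | BrCc1ccc(OC(=O)C(C)(C)C)c2c1O[C@H](c1ccc(OC(=O)C(C)(C)C)cc1OC(=O)C(C)(C)C)[C@H]2c1cc(OC(=O)C(C)(C)C)cc(OC(=O)C(C)(C)C)c1 | intermediate
23 | (2S,5S)-1-{[(2S,3S)-2-[2,4-bis(pivaloyloxy)phenyl]-3-[3,5-bis(pivaloyloxy)phenyl]-4-(pivaloyloxy)-2,3-dihydro-1-benzofuran-7-yl]methyl}-2,5-dimethylthiolan-1-ium tetrafluoroborate | C[C@H]1CC[C@H](C)[S+]1Cc1ccc(OC(=O)C(C)(C)C)c2c1O[C@H](c1ccc(OC(=O)C(C)(C)C)cc1OC(=O)C(C)(C)C)[C@H]2c1cc(OC(=O)C(C)(C)C)cc(OC(=O)C(C)(C)C)c1.F[B-](F)(F)F | intermediate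
24 | 1-bromo-3,5-dimethoxybenzene | COc1cc(Br)cc(OC)c1 | starting material
25 | N-[(2-bromo-4,6-dimethoxyphenyl)methylidene]-N-methylmethanaminium chloride | COc1cc(Br)c(C=[N+](C)C)c(OC)c1.[Cl-] | intermediate
26 | 2-bromo-4,6-dimethoxybenzaldehyde | COc1cc(Br)c(C=O)c(OC)c1 | intermediate
27 | 3,5-dimethoxyphenylmagnesium chloride | COc1cc(OC)cc([Mg]Cl)c1 | starting material
28 | rac-(2-bromo-4,6-dimethoxyphenyl)(3,5-dimethoxyphenyl)methanol (racemic) | COc1cc(OC)cc(c1)C(O)c1c(Br)cc(OC)cc1OC | intermediate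
29 | (2-bromo-4,6-dimethoxyphenyl)(3,5-dimethoxyphenyl)methanone | COc1cc(OC)cc(c1)C(=O)c1c(Br)cc(OC)cc1OC | intermediate
30 | (2-bromo-4,6-dihydroxyphenyl)(3,5-dihydroxyphenyl)methanone | Oc1cc(O)cc(c1)C(=O)c1c(Br)cc(O)cc1O | intermediate
31 | 5-[2-bromo-6-hydroxy-4-(pivaloyloxy)benzoyl]-1,3-phenylene dipivalate | CC(C)(C)C(=O)Oc1cc(OC(=O)C(C)(C)C)cc(c1)C(=O)c1c(Br)cc(OC(=O)C(C)(C)C)cc1O | intermediate
32 | rac-5-{[2-bromo-6-hydroxy-4-(pivaloyloxy)phenyl](hydroxy)methyl}-1,3-phenylene dipivalate (racemic) | CC(C)(C)C(=O)Oc1cc(OC(=O)C(C)(C)C)cc(c1)C(O)c1c(Br)cc(OC(=O)C(C)(C)C)cc1O | intermediate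
33 | rac-5-{[2-bromo-6-hydroxy-4-(pivaloyloxy)phenyl](tosyl)methyl}-1,3-phenylene dipivalate (racemic) | CC(C)(C)C(=O)Oc1cc(OC(=O)C(C)(C)C)cc(c1)C(c1c(Br)cc(OC(=O)C(C)(C)C)cc1O)S(=O)(=O)c1ccc(C)cc1 | intermediate
34 | 5-{[2-bromo-6-oxo-4-(pivaloyloxy)cyclohexa-2,4-dien-1-ylidene]methyl}-1,3-phenylene dipivalate (o-quinone methide, alkene geometry not fixed) | O=C1C=C(OC(=O)C(C)(C)C)C=C(Br)C1=Cc1cc(OC(=O)C(C)(C)C)cc(OC(=O)C(C)(C)C)c1 | intermediate
35 | ylide of 23 (benzylic carbanion on the sulfonium) | C[C@H]1CC[C@H](C)[S+]1[CH-]c1ccc(OC(=O)C(C)(C)C)c2c1O[C@H](c1ccc(OC(=O)C(C)(C)C)cc1OC(=O)C(C)(C)C)[C@H]2c1cc(OC(=O)C(C)(C)C)cc(OC(=O)C(C)(C)C)c1 | intermediate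
36 | betaine from 34 and 35 (phenoxide / sulfonium; C–S carbon has the configuration that inverts to 2S) | [O-]c1cc(OC(=O)C(C)(C)C)cc(Br)c1[C@H](c1cc(OC(=O)C(C)(C)C)cc(OC(=O)C(C)(C)C)c1)[C@H](c1ccc(OC(=O)C(C)(C)C)c2c1O[C@H](c1ccc(OC(=O)C(C)(C)C)cc1OC(=O)C(C)(C)C)[C@H]2c1cc(OC(=O)C(C)(C)C)cc(OC(=O)C(C)(C)C)c1)[S+]1[C@@H](C)CC[C@@H]1C | intermediate
37 | (2S,3S)-4-bromo-3-[3,5-bis(pivaloyloxy)phenyl]-2-{(2S,3S)-2-[2,4-bis(pivaloyloxy)phenyl]-3-[3,5-bis(pivaloyloxy)phenyl]-4-(pivaloyloxy)-2,3-dihydro-1-benzofuran-7-yl}-2,3-dihydro-1-benzofuran-6-yl pivalate | Brc1cc(OC(=O)C(C)(C)C)cc2c1[C@H](c1cc(OC(=O)C(C)(C)C)cc(OC(=O)C(C)(C)C)c1)[C@@H](c1ccc(OC(=O)C(C)(C)C)c3c1O[C@H](c1ccc(OC(=O)C(C)(C)C)cc1OC(=O)C(C)(C)C)[C@H]3c1cc(OC(=O)C(C)(C)C)cc(OC(=O)C(C)(C)C)c1)O2 | intermediate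
38 | 4-ethenylphenyl acetate | CC(=O)Oc1ccc(C=C)cc1 | starting material
39 | (2S,3S)-4-[(E)-2-(4-acetoxyphenyl)ethenyl] analogue of 37 (octapivalate monoacetate of the target) | CC(=O)Oc1ccc(/C=C/c2cc(OC(=O)C(C)(C)C)cc3c2[C@H](c2cc(OC(=O)C(C)(C)C)cc(OC(=O)C(C)(C)C)c2)[C@@H](c2ccc(OC(=O)C(C)(C)C)c4c2O[C@H](c2ccc(OC(=O)C(C)(C)C)cc2OC(=O)C(C)(C)C)[C@H]4c2cc(OC(=O)C(C)(C)C)cc(OC(=O)C(C)(C)C)c2)O3)cc1 | intermediate
40 | CNP0397447.1 (both dihydrobenzofurans 2S,3S-trans, E-stilbene) | Oc1ccc(/C=C/c2cc(O)cc3c2[C@H](c2cc(O)cc(O)c2)[C@@H](c2ccc(O)c4c2O[C@H](c2ccc(O)cc2O)[C@H]4c2cc(O)cc(O)c2)O3)cc1 | target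

## Summary

Total step count: 24.

Longest linear sequence: 12 steps (8 → 9 → 13 → 14 → 15 → 16 → 17 → 21 → 22 → 23 → 37 → 39 → 40; steps 6–14 and 22–24).

Three steps most likely to fail:

1. **Step 12** (first Michael/ring closure). A benzylide has not been proven on this hindered o-quinone methide; the phenoxide may be O-benzylated by the sulfonium salt, and facial control by the thiolane may be incomplete. Fallback: setting out from 6 and 17, bromide 6 is S-alkylated onto achiral tetrahydrothiophene (AgBF4) to give 1-[2,4-bis(pivaloyloxy)benzyl]thiolan-1-ium tetrafluoroborate F1. The same annulation with 17 then gives the trans product as a racemate, i.e. 21 together with its (2R,3R) enantiomer F2, which is removed by preparative chiral SFC. Stereocontrol is thus moved from the reagent to a resolution, and the route is rejoined at 21.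

2. **Step 22** (second Michael/ring closure, fragment union). The bulky chiral ylide may be mismatched with the upper-ring stereocentres, and the o-quinone methide is flanked by bromine. Fallback: setting out from 22 and 33, bromide 22 is converted with tetrahydrothiophene/AgBF4 into the thiolanium salt F3. Its ylide adds to the o-quinone methide from 33 under substrate and thermodynamic (trans) control only, giving 37 together with the diastereomer having a (2R,3R) lower ring F4. Being diastereomers, the two are separated by ordinary silica chromatography or crystallisation, and the route is rejoined at 37.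

3. **Step 23** (late Heck on an ortho-substituted bromide carrying eight esters). Fallback: setting out from 37, the alkene is introduced by Suzuki–Miyaura coupling instead of olefin insertion. (E)-2-(4-Acetoxyphenyl)ethenylboronic acid pinacol ester F5 (from Zr-catalysed hydroboration of 4-ethynylphenyl acetate with pinacolborane) is coupled with 37 using Pd(dppf)Cl2 and anhydrous CsF in dioxane at 80 °C, with retention of the E geometry, and the route is rejoined at 39.

## Further compounds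

F1 | step 12 | 1-[2,4-bis(pivaloyloxy)benzyl]thiolan-1-ium tetrafluoroborate | C1CC[S+](C1)Cc1ccc(OC(=O)C(C)(C)C)cc1OC(=O)C(C)(C)C.F[B-](F)(F)F
F2 | step 12 | (2R,3R) enantiomer of 21 | OCc1ccc(OC(=O)C(C)(C)C)c2c1O[C@@H](c1ccc(OC(=O)C(C)(C)C)cc1OC(=O)C(C)(C)C)[C@@H]2c1cc(OC(=O)C(C)(C)C)cc(OC(=O)C(C)(C)C)c1
F3 | step 22 | 1-{[(2S,3S)-2-[2,4-bis(pivaloyloxy)phenyl]-3-[3,5-bis(pivaloyloxy)phenyl]-4-(pivaloyloxy)-2,3-dihydro-1-benzofuran-7-yl]methyl}thiolan-1-ium tetrafluoroborate | C1CC[S+](C1)Cc1ccc(OC(=O)C(C)(C)C)c2c1O[C@H](c1ccc(OC(=O)C(C)(C)C)cc1OC(=O)C(C)(C)C)[C@H]2c1cc(OC(=O)C(C)(C)C)cc(OC(=O)C(C)(C)C)c1.F[B-](F)(F)F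
F4 | step 22 | diastereomer of 37 with (2R,3R) lower ring and (2S,3S) upper ring | Brc1cc(OC(=O)C(C)(C)C)cc2c1[C@@H](c1cc(OC(=O)C(C)(C)C)cc(OC(=O)C(C)(C)C)c1)[C@H](c1ccc(OC(=O)C(C)(C)C)c3c1O[C@H](c1ccc(OC(=O)C(C)(C)C)cc1OC(=O)C(C)(C)C)[C@H]3c1cc(OC(=O)C(C)(C)C)cc(OC(=O)C(C)(C)C)c1)O2
F5 | step 23 | 4-[(E)-2-(4,4,5,5-tetramethyl-1,3,2-dioxaborolan-2-yl)ethenyl]phenyl acetate | CC(=O)Oc1ccc(/C=C/B2OC(C)(C)C(C)(C)O2)cc1
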